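The time of reading, 4.0 d, lies just beyond my last readings at 3.00 d, so I need a way of bridging the final stretch, not a whole curve.

| flask | X | G | remark | time |
|---|---|---|---|---|
| epsilon | 0.095 M | 0.60 equiv | run made earlier |  |
| zeta | 0.095 M | 2.4 equiv | run made earlier |  |
| alpha | 0.14 M | 1.2 equiv | run made earlier |  |
| flask | 0.095 M | 1.20 equiv |  | 4.0 d |

| run | time / d | X / % | J / % |
|---|---|---|---|
| epsilon | 0.833 | 38 | 10 |
| epsilon | 1.67 | 21 | 13 |
| epsilon | 2.50 | 19 | 16 |
| epsilon | 3.00 | 10 | 17 |
| zeta | 0.250 | 60 | 15 |
| zeta | 0.625 | 32 | 30 |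
| zeta | 1.25 | 17 | 36 |
| zeta | 3.00 | 4 | 45 |
| alpha | 0.250 | 55 | 10 |
| alpha | 0.625 | 31 | 21 |
| alpha | 1.25 | 15 | 23 |
| alpha | 3.00 | 8 | 30 |

(scatter of a reading: 1.5 percentage points)
- a reading or a percentage of J counts all its forms, free or not
* X at 4.0 d, in percent of the X charged
* J at 4.0 d, in percent of the X charged
* D at 4.0 d, in percent of the X charged

The bridge needs two numbers: X at 3.00 d, and the time X then takes to halve. Late in zeta, X falls from 17 % to 4 % in 1.75 d, a half-life of 0.838 d. I take this fall as pseudo-first-order, with the half-life inverse to the G charged. Going from 2.4 equiv to 1.20 equiv gives 1.68 d, my tail half-life: the time X needs to halve late in this flask.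

How good must each number be? The remaining stretch multiplies X by 0.661, so an error in the starting value comes through scaled by that same factor. A half-life of 3.36 d would move the answer from 4.63 % to just 5.69 %. An error of 1.5 percentage points in the starting value would move it by 0.99 points.

The flask's G lies between epsilon and zeta, so I start midway between their readings, at 7.00 %, which gives 4.63 % X at 4.0 d. The same midpoint gives J 31.0 %. That leaves 64.4 % which the readings do not name, so I commit to no value for D.

The forecast gives 6 % X, above my figure, 32 % J and 62 % D, with "D is taken by balance, counted in X units".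

The flask gives 5.59 % X, 30.2 % J and 4.36 % D, with 59.8 % in L.

    G + J → D (k = 0.00110 M⁻¹ min⁻¹)
    X + G → J (k = 0.00280 M⁻¹ min⁻¹)
    2 X → L (k = 0.00600 M⁻¹ min⁻¹)
    E ⇌ J, rate k4*(cs4 - [J]) while solid is left; crystals form when [J] > cs4 (solubility = 6.60 mM, k = 0.00370 min⁻¹)

At 0.666 d the flask's X has a half-life of 1.8 d by its step with G, near my 1.68 d, while G has one of 47 d by its step with J, and 4.0 d is 2.38 tail half-lives but 0.0860 of that slower one. For the neighbour flask with 0.38 M X at the same equivalents, my rule scaled by the charge estimates a tail half-life of 0.419 d, or 0.679 d with G at 61.7 % of its charge at 4.00 d. That makes 4.0 d there about 5.89 estimated half-lives, and that flask holds 0.129 % X and 6.60 % D.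

The runs were computed from invented constants; noise was put on by code.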